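The numbers in the tables are simulated for an exercise; scatter was added.

The constants I wanted were not rate constants but one equilibrium constant, that of target against isomer of the product, and the runs gave it as a plateau.

| flask | substrate | precatalyst | temperature | remark | time |
|---|---|---|---|---|---|
| green | 0.75 M | 5 mol% | 110 °C | run made earlier |  |
| blue | 3 M | 5 mol% | 132 °C | run made earlier |  |
| ochre | 1.5 M | 2.5 mol% | 110 °C | run made earlier |  |
| cedar | 1.5 M | 5 mol% | 120 °C |  | 50 min |
| oak | 1.5 M | 5 mol% | 140 °C |  | 50 min |
| alder | 1.5 M | 5 mol% | 100 °C |  | 50 min |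
| birch | 1.5 M | 5 mol% |  | at 140 °C until 25 min, from then on at 100 °C | 50 min |

| run | time / min | target / % | isomer of the product / % | substrate / % |
|---|---|---|---|---|
| green | 10.0 | 38.3 | 25.8 | 16.3 |
| green | 20.0 | 31.6 | 25.0 | 14.6 |
| green | 30.0 | 27.0 | 22.6 | 12.7 |
| green | 40.0 | 25.6 | 20.5 | 11.7 |
| green | 50.0 | 22.7 | 18.5 | 10.6 |
| blue | 1.33 | 33.3 | 11.7 | 32.5 |
| blue | 4.00 | 21.0 | 8.8 | 21.9 |
| blue | 8.00 | 13.5 | 6.2 | 14.3 |
| blue | 12.0 | 7.8 | 3.7 | 9.1 |
| blue | 15.0 | 7.3 | 3.2 | 8.3 |
| ochre | 4.00 | 41.8 | 22.3 | 25.5 |
| ochre | 12.0 | 36.2 | 26.0 | 16.3 |
| ochre | 25.0 | 29.6 | 23.4 | 13.7 |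
| ochre | 30.0 | 29.2 | 23.0 | 13.2 |
| ochre | 50.0 | 22.4 | 18.3 | 10.0 |

(scatter of a reading: 0.5 percentage points)

1. which flask leads in share of target in all that became target or isomer of the product ("all alike" within 1.5 percentage points) (cedar / oak / alder / birch / all alike)
2. share of target in all that became target or isomer of the product, cedar
3. share of target in all that became target or isomer of the product, oak
4. share of target in all that became target or isomer of the product, alder
5. share of target in all that became target or isomer of the product, birch

In the green run, the plateau ratio [target]/[isomer of the product] over the last three readings was 1.22. The last ochre reading, from another charge, gave 1.22. The amounts fell, green's target from 27.0% to 22.7%, yet the ratio held, so I froze it and dropped the drain from the reckoning. The blue run gave 2.18 at 132 °C.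

I carried the plateau slope, the change of the logarithm of that ratio per unit of inverse temperature: 4090 K.

Two times remained. One was the half-life of the ratio's excess over its plateau, which I read from ochre as 4.12 min. The other was the time a flask had at its temperature, 50 min. That time was far longer, so at ochre's temperature I reckoned on thermodynamic, not kinetic, control.

The slope gave cedar 61.6%, oak 72.6% and alder 47.9%, with oak highest. Birch had 25.0 min to fall back towards alder's plateau. I expected it slightly above that plateau, but alder's temperature was colder than that of any earlier run, so I had no half-life read there.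

The forecast named oak: cedar 61.5% (58.5% to 64.5%), oak 72.5% (68.5% to 76%), alder 49% (44.5% to 54%), birch 52% (47% to 62%). Its ground was that “the target forms first, then equilibrates with the isomer, while all species drain slowly together”.

The flasks gave cedar 61.9%, oak 74.8%, alder 47.9% and birch 53.1%, and oak led.

    isomer of the product ⇌ substrate (k = 5.65 × 10⁻⁴ /s, Ea = 118 kJ/mol)
    precatalyst → catalyst (k = 0.0140 /s, Ea = 92.0 kJ/mol)
    substrate ⇌ dormant form (K = 30.0, k = 4.47 × 10⁻⁴ /s, Ea = 102 kJ/mol, ΔH = −18.0 kJ/mol)
    target + catalyst ⇌ isomer of the product + catalyst, rate k4*[catalyst]*[target] forward; the back reaction follows from the equilibrium constant (K = 1.10, k = 0.00119 /M/s, Ea = 99.0 kJ/mol, ΔH = −38.0 kJ/mol)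
    substrate ⇌ target (K = 2.86, k = 0.00194 /s, Ea = 116 kJ/mol, ΔH = −44.0 kJ/mol)
    (constants at 100 °C)

Oak's share stood 27 percentage points above alder's, and with the temperature taken off the conversion of isomer of the product into substrate it stood 12 points above, so that step's temperature response is part of the reason. Birch left oak's share at the change and ended 5.2 points above my alder plateau. For the alder flask kept at 125 °C, the slope gave 64.6%, and that flask gave 65.9%.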